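**Retrosynthetic overview** (tetralin numbering; ring A = dimethoxybenzo ring, ring B = saturated ring, ring C = pendant aryl)

1. The target is read as the all-cis (1S,2S,3R) isomer: C2–H and C3–H are cis to each other and anti to the C1 aryl, so the last step is a syn hydrogenation of a C2=C3 alkene from the face opposite ring C.
2. Ring B with C2=C3 is a Diels–Alder cyclohexene. C4–C4a and C8a–C1 are cut together: the diene is C1–C4 (a Z-1-aryl-2,3-bis(methoxymethyl)butadiene) and the dienophile is the C4a=C8a edge of ring A.
3. Enabling feature: ring A carries oxygen only at C6/C7 and hydrogen at C5/C8, so it maps onto 2,3-dimethoxy-1,4-benzoquinone. Its carbonyls at C5/C8 activate the C4a=C8a bond and bind a chiral Lewis acid, and are removed afterwards (enolization, bis-triflate, hydrogenolysis).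
4. The diene comes from 1,4-dimethoxybut-2-yne and ethylene (enyne metathesis), then Heck arylation with 4-iodoveratrole.
5. Ring order: ring C is bought, ring B is formed in the key step onto a non-aromatic ring A, ring A is aromatized late, and C2/C3 are set last.

Key step: step 3

Assumption: the oxazaborolidinium catalyst is used as the hand that gives 7, as checked on the first adduct; both hands are equally available.

**Step 1**
Reactants: 1 1,4-dimethoxybut-2-yne; 2 ethylene
Product: 3 2,3-bis(methoxymethyl)buta-1,3-diene
Conditions: ethylene (1 atm), second-generation Grubbs catalyst (H2IMes)(PCy3)Cl2Ru=CHPh (5 mol %), toluene, 80 °C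
Reagents that add atoms: none
Why: Ethylene–alkyne cross enyne metathesis turns an internal alkyne into a 2,3-disubstituted butadiene, propargylic ethers are good substrates, and no stereocenter or alkene geometry is created.

**Step 2**
Reactants: 3 2,3-bis(methoxymethyl)buta-1,3-diene; 4 4-iodo-1,2-dimethoxybenzene
Product: 5 (Z)-1-(3,4-dimethoxyphenyl)-2,3-bis(methoxymethyl)buta-1,3-diene
Conditions: Pd(OAc)2 (5 mol %), P(o-tol)3 (10 mol %), K2CO3, Bu4NBr, DMF, 80 °C; 3 in threefold excess
Reagents that add atoms: none
Why: In this Mizoroki–Heck arylation of a conjugated diene the arylpalladium adds to a terminal CH2, and β-hydride elimination from the allylpalladium intermediate should give the conjugated 1-aryl diene with the aryl trans to the bulkier dienyl branch (Z by CIP, the geometry needed for the cycloaddition), while excess 3 suppresses double arylation.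

**Step 3**
Reactants: 5 (Z)-1-(3,4-dimethoxyphenyl)-2,3-bis(methoxymethyl)buta-1,3-diene; 6 2,3-dimethoxy-1,4-benzoquinone
Product: 7 (4aR,5R,8aS)-5-(3,4-dimethoxyphenyl)-2,3-dimethoxy-6,7-bis(methoxymethyl)-4a,5,8,8a-tetrahydronaphthalene-1,4-dione
Conditions: 3,3-diphenyl-1-(o-tolyl)tetrahydro-1H,3H-pyrrolo[1,2-c][1,3,2]oxazaborole (20 mol %, of the handedness that delivers the (4aR,5R,8aS) adduct) activated with Tf2NH (18 mol %), CH2Cl2, −78 → −20 °C; 5 (1.2 equiv)
Reagents that add atoms: none
Why: The protonated oxazaborolidine binds one quinone carbonyl and lowers the LUMO of that enone, so 5 adds in a concerted, asynchronous [4+2] cycloaddition to the unsubstituted C5=C6 bond of 6 and not to the deactivated dimethoxy-substituted bond; the closest known reaction type is the oxazaborolidinium-catalyzed enantioselective Diels–Alder reaction of quinones with substituted dienes. Ring B is closed by this intermolecular [4+2] cycloaddition, suprafacial on both partners, which joins the diene termini to the two quinone carbons that become C4a and C8a and gives a cis ring fusion. The aryl-bearing stereocenter is controlled by three elements together: the catalyst shields one face of the bound enone, the unsubstituted diene terminus (largest HOMO coefficient of a 1-aryl diene) bonds to the β-carbon of the bound enone, and the endo transition state places the aryl cis to the dione ring. Because the two ring-fusion centers are erased in step 4, each of these selectivities translates directly into enantiomeric purity at the surviving center, which is why a strongly face- and orientation-discriminating cationic catalyst is used at low temperature. The Z geometry of 5 puts the aryl on the outside of the s-cis diene so that it can react, and the slight excess of diene should prevent oxidation of the adduct by unreacted quinone.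

**Step 4**
Reactants: 7 (4aR,5R,8aS)-5-(3,4-dimethoxyphenyl)-2,3-dimethoxy-6,7-bis(methoxymethyl)-4a,5,8,8a-tetrahydronaphthalene-1,4-dione
Product: 9 (5R)-5-(3,4-dimethoxyphenyl)-2,3-dimethoxy-6,7-bis(methoxymethyl)-5,8-dihydronaphthalene-1,4-diyl bis(trifluoromethanesulfonate), via hydroquinone 8 (not isolated)
Conditions: Et3N (4 equiv), CH2Cl2, 0 °C → rt, argon; then Tf2O (2.5 equiv), −78 → 0 °C
Reagents that add atoms: trifluoromethanesulfonic anhydride (Tf2O), O=S(=O)(C(F)(F)F)OS(=O)(=O)C(F)(F)F
Why: Base-mediated double enolization of the ene-dione is driven by aromatization of ring A and removes only the two ring-fusion hydrogens, so the aryl-bearing center is untouched, and the air-sensitive hydroquinone is O-triflated in the same flask (phenol triflation).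

**Step 5**
Reactants: 9 (5R)-5-(3,4-dimethoxyphenyl)-2,3-dimethoxy-6,7-bis(methoxymethyl)-5,8-dihydronaphthalene-1,4-diyl bis(trifluoromethanesulfonate)
Product: 10 (1S)-1-(3,4-dimethoxyphenyl)-6,7-dimethoxy-2,3-bis(methoxymethyl)-1,4-dihydronaphthalene
Conditions: Pd(OAc)2 (10 mol %), 1,3-bis(diphenylphosphino)propane (dppp, 12 mol %), HCO2H (6 equiv), Et3N (9 equiv), DMF, 80 °C
Reagents that add atoms: none
Why: In this palladium-catalyzed transfer hydrogenolysis of aryl triflates, zerovalent palladium inserts into each C–OTf bond, formate delivers hydride with loss of CO2, and reductive elimination leaves C5–H and C8–H; the hindered tetrasubstituted alkene and the C1 center should not be engaged.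

**Step 6**
Reactants: 10 (1S)-1-(3,4-dimethoxyphenyl)-6,7-dimethoxy-2,3-bis(methoxymethyl)-1,4-dihydronaphthalene
Product: 11 (1S,2S,3R)-1-(3,4-dimethoxyphenyl)-6,7-dimethoxy-2,3-bis(methoxymethyl)-1,2,3,4-tetrahydronaphthalene
Conditions: H2 (50 bar), [Ir(cod)(PCy3)(py)]PF6 (5 mol %), CH2Cl2, rt
Reagents that add atoms: none
Why: Crabtree-type homogeneous hydrogenation should add H2 syn to the tetrasubstituted C2=C3 bond from the face opposite the C1 aryl, which is held pseudo-axial by allylic strain with the C2 methoxymethyl group and by the peri C8–H, so both new C–H bonds are anti to the aryl and both methoxymethyl groups end up cis to it (all-cis 1S,2S,3R); the cationic iridium catalyst is chosen because it reduces tetrasubstituted alkenes with little of the double-bond migration and dehydrogenation expected with Pd/C.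

**Compound list**

1 | 1,4-dimethoxybut-2-yne | COCC#CCOC | starting material
2 | ethylene | C=C | starting material
3 | 2,3-bis(methoxymethyl)buta-1,3-diene | COCC(=C)C(=C)COC | intermediate
4 | 4-iodo-1,2-dimethoxybenzene | COc1ccc(I)cc1OC | starting material
5 | (Z)-1-(3,4-dimethoxyphenyl)-2,3-bis(methoxymethyl)buta-1,3-diene (aryl cis to the C2 methoxymethyl group, trans to the C3 vinyl branch) | COC/C(=C\c1ccc(OC)c(OC)c1)C(=C)COC | intermediate
6 | 2,3-dimethoxy-1,4-benzoquinone | COC1=C(OC)C(=O)C=CC1=O | starting material
7 | (4aR,5R,8aS)-5-(3,4-dimethoxyphenyl)-2,3-dimethoxy-6,7-bis(methoxymethyl)-4a,5,8,8a-tetrahydronaphthalene-1,4-dione (cis ring fusion, aryl trans to the adjacent ring-fusion hydrogen) | COCC1=C(COC)[C@@H](c2ccc(OC)c(OC)c2)[C@H]3C(=O)C(OC)=C(OC)C(=O)[C@H]3C1 | intermediate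
8 | (5R)-5-(3,4-dimethoxyphenyl)-2,3-dimethoxy-6,7-bis(methoxymethyl)-5,8-dihydronaphthalene-1,4-diol | COCC1=C(COC)[C@@H](c2ccc(OC)c(OC)c2)c3c(O)c(OC)c(OC)c(O)c3C1 | intermediate (not isolated)
9 | (5R)-5-(3,4-dimethoxyphenyl)-2,3-dimethoxy-6,7-bis(methoxymethyl)-5,8-dihydronaphthalene-1,4-diyl bis(trifluoromethanesulfonate) | COCC1=C(COC)[C@@H](c2ccc(OC)c(OC)c2)c3c(OS(=O)(=O)C(F)(F)F)c(OC)c(OC)c(OS(=O)(=O)C(F)(F)F)c3C1 | intermediate
10 | (1S)-1-(3,4-dimethoxyphenyl)-6,7-dimethoxy-2,3-bis(methoxymethyl)-1,4-dihydronaphthalene | COCC1=C(COC)[C@@H](c2ccc(OC)c(OC)c2)c3cc(OC)c(OC)cc3C1 | intermediate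
11 | (1S,2S,3R)-1-(3,4-dimethoxyphenyl)-6,7-dimethoxy-2,3-bis(methoxymethyl)-1,2,3,4-tetrahydronaphthalene (all-cis) | COC[C@@H]1Cc2cc(OC)c(OC)cc2[C@H](c2ccc(OC)c(OC)c2)[C@@H]1COC | target

**Totals**

Total step count: 6. Longest linear sequence: 6 steps (1 → 3 → 5 → 7 → 9 → 10 → 11).

**Steps most likely to fail**

Step 3. The risks are poor facial or orientational discrimination (each lowers the enantiomeric purity once the ring-fusion centers are erased), slow reaction at the hindered aryl-bearing diene terminus, and oxidation of the adduct by the quinone in the flask. The fallback sets out from 5 and changes the dienophile to an aryne. Commercial 4,5-dimethoxy-2-(trimethylsilyl)phenyl trifluoromethanesulfonate with CsF in MeCN at rt generates 4,5-dimethoxybenzyne F1. Diene 5 traps it in an aryne Diels–Alder reaction that forms the same two bonds and gives racemic 1-(3,4-dimethoxyphenyl)-6,7-dimethoxy-2,3-bis(methoxymethyl)-1,4-dihydronaphthalene F2 directly at the aromatic oxidation level. Preparative chromatography on a chiral stationary phase then separates the enantiomers, and the route is rejoined at 10 (steps 4 and 5 are not needed).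

Step 6. The risks are slow reduction of the tetrasubstituted alkene, migration of the double bond into conjugation, dehydrogenation to the arylnaphthalene, and insufficient facial discrimination. The fallback sets out from 9 and inverts the order of the last two operations. The alkene is hydrogenated at the bis-triflate stage with H2 and [Ir(cod)(PCy3)(py)]PF6 in CH2Cl2; there the C8 triflate peri to C1 adds a second buttress that holds the aryl pseudo-axial. This should give (5S,6S,7R)-5-(3,4-dimethoxyphenyl)-2,3-dimethoxy-6,7-bis(methoxymethyl)-5,6,7,8-tetrahydronaphthalene-1,4-diyl bis(trifluoromethanesulfonate) F3. The two triflates are then removed with Pd(OAc)2, dppp, HCO2H and Et3N in DMF at 80 °C, so that palladium hydride meets only the robust tetralin, and the route is rejoined at 11.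

Step 2. The risks are formation of the wrong alkene geometry, β-hydride elimination toward the methoxymethyl group, and a second arylation at the other diene terminus. The fallback sets out from 1 and makes the C1=C2 bond by metathesis instead of making the aryl–C1 bond by palladium. Cross enyne metathesis of 1 with commercial 3,4-dimethoxystyrene is run with the second-generation Hoveyda–Grubbs catalyst (H2IMes)Cl2Ru=CH(C6H4-2-OiPr) in toluene at 80 °C, and the geometric isomers are equilibrated with catalytic I2 under light. Only the Z isomer can adopt the reactive s-cis form with the aryl outside. The route is rejoined at 5, and this fallback makes no compound outside the list (entry F0).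

**Further compounds**

F1 | step 3 | 4,5-dimethoxybenzyne | COC1=CC#CC=C1OC
F2 | step 3 | racemic 1-(3,4-dimethoxyphenyl)-6,7-dimethoxy-2,3-bis(methoxymethyl)-1,4-dihydronaphthalene | COCC1=C(COC)C(c2ccc(OC)c(OC)c2)c3cc(OC)c(OC)cc3C1
F3 | step 6 | (5S,6S,7R)-5-(3,4-dimethoxyphenyl)-2,3-dimethoxy-6,7-bis(methoxymethyl)-5,6,7,8-tetrahydronaphthalene-1,4-diyl bis(trifluoromethanesulfonate) | COC[C@@H]1Cc2c(OS(=O)(=O)C(F)(F)F)c(OC)c(OC)c(OS(=O)(=O)C(F)(F)F)c2[C@H](c3ccc(OC)c(OC)c3)[C@@H]1COC
F0 | step 2 | none | none
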